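**Plan**

1. Locants: ring A (1,2-dioxane) is O1–O2–C3–C4–C4a–C7a; ring B (γ-lactone) is C4a–O5–C6(=O)–C7–C7a; the side chain C1′–C10′ sits on C3.
2. Retrosynthesis: cut C7′=C8′ (olefination); then, in one operation, the ring-A bond C3–C4 and the ring-B bond O5–C4a (peroxycarbenium Prins cyclisation ended by lactonisation); then O1–C7a (conjugate peroxidation). This leaves hydroperoxy ketal 4 and dienal 7.
3. Enabling feature: C3 carries O2, a methyl and the chain, so it is a ketone carbon at the peroxyketal level; C4 is a CH2 between the two tertiary C–O carbons C3 and C4a (a Prins retron whose alkene C4a=C4 is an isopropenyl group on C7a); the C6 carboxyl lies five atoms from C4a and can quench the cation that ring-A closure leaves.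
4. Forward: chain hydroperoxide 4 (steps 1–2) and dienal 7 (step 3) are joined at O1–C7a (step 4); the aldehyde is oxidised (step 5); rings A and B form together (step 6); desilylation, oxidation and diene formation follow (steps 7–9).
5. Stereochemistry: C7a from the amine catalyst in step 4; C4a from the cis ring fusion and C3 from the chair transition state in step 6; both diene bonds E from the cinnamyl phosphonate and the olefination.

Key step: step 6

Remark: hydroperoxide 4 is racemic at its ketal carbon; this carbon becomes planar in step 6, so 8, 9 and 10 are carried as pairs of epimers and drawn without a descriptor there.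

Step 1
Reactants: 1 (6-bromohexyloxy)(tert-butyl)dimethylsilane; 2 2-methylallylmagnesium chloride
Product: 3 tert-butyldimethyl[(8-methylnon-8-en-1-yl)oxy]silane
Conditions: Li2CuCl4 (3 mol%), THF, −20 °C to rt
Reagents that add atoms: none
Why: Copper-catalysed sp3–sp3 cross-coupling of an allylic Grignard reagent with a primary alkyl bromide, to which the silyl ether is inert; no stereocentre is formed.

Step 2
Reactants: 3 tert-butyldimethyl[(8-methylnon-8-en-1-yl)oxy]silane
Product: 4 9-[(tert-butyldimethylsilyl)oxy]-2-methoxynonan-2-yl hydroperoxide (racemic)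
Conditions: O3, CH2Cl2/MeOH (3:1), NaHCO3, −78 °C; N2 purge, no reductive work-up
Reagents that add atoms: ozone, [O-][O+]=O; methanol, CO
Why: Criegee ozonolysis in which the primary ozonide of the 1,1-disubstituted alkene splits into formaldehyde and the more substituted carbonyl oxide, which methanol traps as the α-methoxy hydroperoxide; the ketal carbon forms racemic and is planarised again in step 6.

Step 3
Reactants: 5 methacrolein (2-methylprop-2-enal); 6 (triphenylphosphoranylidene)acetaldehyde
Product: 7 (2E)-4-methylpenta-2,4-dienal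
Conditions: PhMe, 80 °C, excess of 5; distillation
Reagents that add atoms: none
Why: Wittig olefination with a stabilised formylmethylene ylide, which gives the E alkene, the excess of the more electrophilic methacrolein holding back a second homologation.

Step 4
Reactants: 4 9-[(tert-butyldimethylsilyl)oxy]-2-methoxynonan-2-yl hydroperoxide; 7 (2E)-4-methylpenta-2,4-dienal
Product: 8 (3R)-3-({9-[(tert-butyldimethylsilyl)oxy]-2-methoxynonan-2-yl}peroxy)-4-methylpent-4-enal (both epimers at the ketal carbon)
Conditions: (R)-2-{bis[3,5-bis(trifluoromethyl)phenyl][(trimethylsilyl)oxy]methyl}pyrrolidine (10 mol%), PhCO2H (10 mol%), PhMe, −20 °C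
Reagents that add atoms: none
Why: Amine-catalysed enantioselective conjugate peroxidation of an enal (oxa-Michael addition through the iminium ion), in which the hydroperoxide oxygen adds to the β-carbon of the s-trans E-iminium ion on the face away from the diaryl(silyloxy)methyl group of the R catalyst and so sets 3R, while the acid co-catalyst and the low temperature favour protonation of the peroxy-enamine over its closure to an epoxide.

Step 5
Reactants: 8 (3R)-3-({9-[(tert-butyldimethylsilyl)oxy]-2-methoxynonan-2-yl}peroxy)-4-methylpent-4-enal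
Product: 9 (3R)-3-({9-[(tert-butyldimethylsilyl)oxy]-2-methoxynonan-2-yl}peroxy)-4-methylpent-4-enoic acid
Conditions: NaClO2, NaH2PO4, 2-methylbut-2-ene, t-BuOH/H2O, 0 °C
Reagents that add atoms: sodium chlorite, [Na+].[O-]Cl=O
Why: Pinnick oxidation, which turns the aldehyde into the acid under buffered conditions that should leave the peroxide, the peroxyketal, the alkene (shielded by the chlorine scavenger) and the β-stereocentre untouched.

Step 6
Reactants: 9 (3R)-3-({9-[(tert-butyldimethylsilyl)oxy]-2-methoxynonan-2-yl}peroxy)-4-methylpent-4-enoic acid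
Product: 13 (3S,4aR,7aR)-3-{7-[(tert-butyldimethylsilyl)oxy]heptyl}-3,4a-dimethyltetrahydrofuro[3,2-c][1,2]dioxin-6(3H)-one, via silyl ester 10 (not isolated), via peroxycarbenium ion 11 (not isolated), via dioxanyl cation 12 (not isolated)
Conditions: N,O-bis(trimethylsilyl)acetamide (1.1 equiv), CH2Cl2, 0 °C; then Me3SiOTf (20 mol%), −78 °C; aq. NaHCO3
Reagents that add atoms: none
Why: Proposed new method: Me3SiOTf removes the methoxy group of the mixed peroxyketal 10 (the more basic oxygen, so the O–O bond stays) to give peroxycarbenium ion 11, whose cationic carbon is attacked by the terminal CH2 of the isopropenyl group to form the C3–C4 bond, and the tertiary cation 12 left at C4a is captured by the carbonyl oxygen of the silyl ester, which then gives up Me3Si+ and regenerates the catalyst. The closest known reaction types are Lewis-acid-mediated additions of alkenes, allylsilanes and silyl enol ethers to peroxycarbenium ions made from monoperoxyketals, including intramolecular closures to 1,2-dioxanes, and cation–olefin cyclisations ended by a carboxyl group to give lactones; new is their union in one cascade on a β-peroxy acid. Ring A closes 6-endo-trig with respect to the alkene (the C=O+ unit is endocyclic as well) and ring B closes 5-exo-trig onto the same alkene carbon. C4a is controlled by C7a, because the two-atom carboxymethyl tether can reach the cation only on its own face, which enforces the cis ring fusion (4aR from 7aR). C3 is controlled by a chair transition state in which the carboxymethyl arm on C7a is axial (this avoids A(1,2) strain with the methyl on the alkene and places the ester anti to the forming C–C bond) and the methyl group on the peroxycarbenium carbon, smaller than the heptyl chain, sits syn to the O–O bond and hence axial, which puts the chain equatorial and should give 3S. The step needs ionisation at OMe and not at the allylic C7a–O bond, C–C bond formation ahead of fragmentation or proton loss, and face selection at C3; these should be secured by the methoxy leaving group, the nucleophilic 1,1-disubstituted alkene held in reach of the cation, the non-nucleophilic triflate counter-ion, the temperature of −78 °C and the methyl/heptyl size difference.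

Step 7
Reactants: 13 (3S,4aR,7aR)-3-{7-[(tert-butyldimethylsilyl)oxy]heptyl}-3,4a-dimethyltetrahydrofuro[3,2-c][1,2]dioxin-6(3H)-one
Product: 14 (3S,4aR,7aR)-3-(7-hydroxyheptyl)-3,4a-dimethyltetrahydrofuro[3,2-c][1,2]dioxin-6(3H)-one
Conditions: HF·pyridine, THF, 0 °C to rt
Reagents that add atoms: none
Why: Fluoride-driven cleavage of the primary silyl ether under mildly acidic conditions, to which the lactone and the dialkyl peroxide are inert.

Step 8
Reactants: 14 (3S,4aR,7aR)-3-(7-hydroxyheptyl)-3,4a-dimethyltetrahydrofuro[3,2-c][1,2]dioxin-6(3H)-one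
Product: 15 7-[(3S,4aR,7aR)-3,4a-dimethyl-6-oxotetrahydro-3H-furo[3,2-c][1,2]dioxin-3-yl]heptanal
Conditions: Dess–Martin periodinane, NaHCO3, CH2Cl2, rt
Reagents that add atoms: none
Why: Dess–Martin oxidation of the primary alcohol to the aldehyde under neutral, non-reducing conditions that do not touch the O–O bond.

Step 9
Reactants: 15 7-[(3S,4aR,7aR)-3,4a-dimethyl-6-oxotetrahydro-3H-furo[3,2-c][1,2]dioxin-3-yl]heptanal; 16 diethyl [(2E)-3-phenylprop-2-en-1-yl]phosphonate
Product: 17 plakortolide Q, (3S,4aR,7aR)-3,4a-dimethyl-3-[(7E,9E)-10-phenyldeca-7,9-dien-1-yl]tetrahydrofuro[3,2-c][1,2]dioxin-6(3H)-one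
Conditions: 16, NaN(SiMe3)2 (0.95 equiv relative to 16), THF, −78 °C; then 15, −78 to 0 °C
Reagents that add atoms: none
Why: Horner–Wadsworth–Emmons olefination with the α-anion of an allylic phosphonate, which should form the new C7′=C8′ bond E by reversible addition and elimination from the more stable adduct while the E styryl bond of 16 is carried over, the anion being fully formed before the base-sensitive aldehyde is added.

**Compound list**

1 | (6-bromohexyloxy)(tert-butyl)dimethylsilane | BrCCCCCCO[Si](C)(C)C(C)(C)C | starting material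
2 | 2-methylallylmagnesium chloride | C=C(C)C[Mg]Cl | starting material
3 | tert-butyldimethyl[(8-methylnon-8-en-1-yl)oxy]silane | C=C(C)CCCCCCCO[Si](C)(C)C(C)(C)C | intermediate
4 | 9-[(tert-butyldimethylsilyl)oxy]-2-methoxynonan-2-yl hydroperoxide (racemic) | CC(OC)(OO)CCCCCCCO[Si](C)(C)C(C)(C)C | intermediate
5 | methacrolein (2-methylprop-2-enal) | C=C(C)C=O | starting material
6 | (triphenylphosphoranylidene)acetaldehyde | O=CC=P(c1ccccc1)(c1ccccc1)c1ccccc1 | starting material
7 | (2E)-4-methylpenta-2,4-dienal | C=C(C)/C=C/C=O | intermediate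
8 | (3R)-3-({9-[(tert-butyldimethylsilyl)oxy]-2-methoxynonan-2-yl}peroxy)-4-methylpent-4-enal (both ketal epimers) | O=CC[C@H](C(C)=C)OOC(C)(OC)CCCCCCCO[Si](C)(C)C(C)(C)C | intermediate
9 | (3R)-3-({9-[(tert-butyldimethylsilyl)oxy]-2-methoxynonan-2-yl}peroxy)-4-methylpent-4-enoic acid (both ketal epimers) | OC(=O)C[C@H](C(C)=C)OOC(C)(OC)CCCCCCCO[Si](C)(C)C(C)(C)C | intermediate
10 | trimethylsilyl (3R)-3-({9-[(tert-butyldimethylsilyl)oxy]-2-methoxynonan-2-yl}peroxy)-4-methylpent-4-enoate (silyl ester, formed in the flask) | C[Si](C)(C)OC(=O)C[C@H](C(C)=C)OOC(C)(OC)CCCCCCCO[Si](C)(C)C(C)(C)C | intermediate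
11 | {9-[(tert-butyldimethylsilyl)oxy]nonan-2-ylidene}{[(3R)-2-methyl-5-oxo-5-[(trimethylsilyl)oxy]pent-1-en-3-yl]oxy}oxonium triflate (peroxycarbenium ion, formed in the flask) | C[Si](C)(C)OC(=O)C[C@H](C(C)=C)O[O+]=C(C)CCCCCCCO[Si](C)(C)C(C)(C)C.[O-]S(=O)(=O)C(F)(F)F | intermediate
12 | (3R,6S)-6-{7-[(tert-butyldimethylsilyl)oxy]heptyl}-4,6-dimethyl-3-{2-oxo-2-[(trimethylsilyl)oxy]ethyl}-1,2-dioxan-4-ylium triflate (dioxanyl cation, formed in the flask) | C[C@]1(CCCCCCCO[Si](C)(C)C(C)(C)C)C[C+](C)[C@@H](CC(=O)O[Si](C)(C)C)OO1.[O-]S(=O)(=O)C(F)(F)F | intermediate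
13 | (3S,4aR,7aR)-3-{7-[(tert-butyldimethylsilyl)oxy]heptyl}-3,4a-dimethyltetrahydrofuro[3,2-c][1,2]dioxin-6(3H)-one | C[C@]1(CCCCCCCO[Si](C)(C)C(C)(C)C)C[C@@]2(C)OC(=O)C[C@H]2OO1 | intermediate
14 | (3S,4aR,7aR)-3-(7-hydroxyheptyl)-3,4a-dimethyltetrahydrofuro[3,2-c][1,2]dioxin-6(3H)-one | C[C@]1(CCCCCCCO)C[C@@]2(C)OC(=O)C[C@H]2OO1 | intermediate
15 | 7-[(3S,4aR,7aR)-3,4a-dimethyl-6-oxotetrahydro-3H-furo[3,2-c][1,2]dioxin-3-yl]heptanal | C[C@]1(CCCCCCC=O)C[C@@]2(C)OC(=O)C[C@H]2OO1 | intermediate
16 | diethyl [(2E)-3-phenylprop-2-en-1-yl]phosphonate | CCOP(=O)(C/C=C/c1ccccc1)OCC | starting material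
17 | plakortolide Q, (3S,4aR,7aR)-3,4a-dimethyl-3-[(7E,9E)-10-phenyldeca-7,9-dien-1-yl]tetrahydrofuro[3,2-c][1,2]dioxin-6(3H)-one | C[C@]1(CCCCCC/C=C/C=C/c2ccccc2)C[C@@]2(C)OC(=O)C[C@H]2OO1 | target

**Step count and risks**

Total steps: 9. Longest linear sequence: 8 (steps 1, 2, 4, 5, 6, 7, 8, 9); step 3 is a one-step branch.

Step 6 (labelled step). What may go wrong: the peroxycarbenium ion may fragment or lose a proton before the C–C bond forms; the tertiary cation may eliminate instead of being captured by the ester; and face selection at C3 may be incomplete if the chain competes with the methyl for the axial position. Fallback, in which ring A is closed with termination by loss of silicon and ring B is closed in a separate step: it sets out from 4 and 6 and comes back at 13. Commercial 2-[(trimethylsilyl)methyl]prop-2-en-1-ol (C=C(CO)C[Si](C)(C)C) is oxidised with MnO2 to 2-[(trimethylsilyl)methyl]prop-2-enal F1. A Wittig reaction with 6 gives (2E)-4-[(trimethylsilyl)methyl]penta-2,4-dienal F2. Conjugate peroxidation with 4 under the conditions of step 4 gives (3R)-3-({9-[(tert-butyldimethylsilyl)oxy]-2-methoxynonan-2-yl}peroxy)-4-[(trimethylsilyl)methyl]pent-4-enal F3, and Pinnick oxidation gives (3R)-3-({9-[(tert-butyldimethylsilyl)oxy]-2-methoxynonan-2-yl}peroxy)-4-[(trimethylsilyl)methyl]pent-4-enoic acid F4. Me3SiOTf at −78 °C then closes ring A by capture of the peroxycarbenium ion by the allylsilane, a known way to 1,2-dioxanes in which the β-silyl cation simply loses Me3Si+, to give 2-[(3R,6S)-6-{7-[(tert-butyldimethylsilyl)oxy]heptyl}-6-methyl-4-methylidene-1,2-dioxan-3-yl]acetic acid F5. Catalytic CF3SO3H in CH2Cl2 (Markovnikov lactonisation of a γ,δ-unsaturated acid, the acid reaching the tertiary cation only on its own face) closes ring B and gives 13. The larger CH2SiMe3 group on the alkene should reinforce the A(1,2) preference for the axial arm.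

Step 4. What may go wrong: the peroxy-enamine may close to the epoxy aldehyde with loss of the chain as its hemiketal; the hydroperoxide may add at the diene terminus; and the enantioselectivity may be poor because the structure of 4 is fixed by the target and cannot be tuned. Fallback, in which the asymmetric C–O bond formation is uncoupled from the chain and the fragments are joined by peroxyketal exchange at O2–C3: it sets out from 7 and 3 and comes back at 9. 1,1-Diphenylethylene is ozonised in methanol to methoxy(diphenyl)methyl hydroperoxide F6, a carrier hydroperoxide whose bulk can be varied freely. Conjugate peroxidation of 7 with F6 (catalyst as in step 4) gives (3R)-3-{[methoxy(diphenyl)methyl]peroxy}-4-methylpent-4-enal F7, and Pinnick oxidation gives (3R)-3-{[methoxy(diphenyl)methyl]peroxy}-4-methylpent-4-enoic acid F8. Aqueous acetic acid hydrolyses the benzophenone-derived peroxyketal to (3R)-3-hydroperoxy-4-methylpent-4-enoic acid F9. In parallel, 3 is ozonised in CH2Cl2 with Me2S work-up to 9-[(tert-butyldimethylsilyl)oxy]nonan-2-one F10, and HC(OMe)3 with pyridinium 4-toluenesulfonate gives tert-butyl[(8,8-dimethoxynonyl)oxy]dimethylsilane F11. Exchange of one methoxy group of F11 by the hydroperoxide F9 (pyridinium 4-toluenesulfonate, CH2Cl2, 0 °C) gives 9.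

Step 9. What may go wrong: the phosphonate anion or the intermediate alkoxide may enolise the lactone, which leads to β-elimination of the peroxide and opening of ring A; and the E selectivity at C7′=C8′ may be incomplete. Fallback, a less basic and stereorandom olefination followed by thermodynamic correction of the geometry: it sets out from 15 and comes back at 17. Commercial [(2E)-3-phenylprop-2-en-1-yl]triphenylphosphonium chloride is converted in a separate flask with NaN(SiMe3)2 into the semi-stabilised ylide, which is far less basic than the phosphonate anion. The ylide solution is added to 15 at −78 °C and should give 17 together with its 7′Z isomer, (3S,4aR,7aR)-3,4a-dimethyl-3-[(7Z,9E)-10-phenyldeca-7,9-dien-1-yl]tetrahydrofuro[3,2-c][1,2]dioxin-6(3H)-one F12. Catalytic I2 in CH2Cl2 under daylight then isomerises F12 to the more stable E,E diene 17.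

**Further compounds**

F1 | step 6 | 2-[(trimethylsilyl)methyl]prop-2-enal | C=C(C[Si](C)(C)C)C=O
F2 | step 6 | (2E)-4-[(trimethylsilyl)methyl]penta-2,4-dienal | C=C(C[Si](C)(C)C)/C=C/C=O
F3 | step 6 | (3R)-3-({9-[(tert-butyldimethylsilyl)oxy]-2-methoxynonan-2-yl}peroxy)-4-[(trimethylsilyl)methyl]pent-4-enal | O=CC[C@H](C(=C)C[Si](C)(C)C)OOC(C)(OC)CCCCCCCO[Si](C)(C)C(C)(C)C
F4 | step 6 | (3R)-3-({9-[(tert-butyldimethylsilyl)oxy]-2-methoxynonan-2-yl}peroxy)-4-[(trimethylsilyl)methyl]pent-4-enoic acid | OC(=O)C[C@H](C(=C)C[Si](C)(C)C)OOC(C)(OC)CCCCCCCO[Si](C)(C)C(C)(C)C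
F5 | step 6 | 2-[(3R,6S)-6-{7-[(tert-butyldimethylsilyl)oxy]heptyl}-6-methyl-4-methylidene-1,2-dioxan-3-yl]acetic acid | C[C@]1(CCCCCCCO[Si](C)(C)C(C)(C)C)CC(=C)[C@@H](CC(=O)O)OO1
F6 | step 4 | methoxy(diphenyl)methyl hydroperoxide | COC(OO)(c1ccccc1)c1ccccc1
F7 | step 4 | (3R)-3-{[methoxy(diphenyl)methyl]peroxy}-4-methylpent-4-enal | O=CC[C@H](C(C)=C)OOC(OC)(c1ccccc1)c1ccccc1
F8 | step 4 | (3R)-3-{[methoxy(diphenyl)methyl]peroxy}-4-methylpent-4-enoic acid | OC(=O)C[C@H](C(C)=C)OOC(OC)(c1ccccc1)c1ccccc1
F9 | step 4 | (3R)-3-hydroperoxy-4-methylpent-4-enoic acid | OC(=O)C[C@H](C(C)=C)OO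
F10 | step 4 | 9-[(tert-butyldimethylsilyl)oxy]nonan-2-one | CC(=O)CCCCCCCO[Si](C)(C)C(C)(C)C
F11 | step 4 | tert-butyl[(8,8-dimethoxynonyl)oxy]dimethylsilane | CC(OC)(OC)CCCCCCCO[Si](C)(C)C(C)(C)C
F12 | step 9 | (3S,4aR,7aR)-3,4a-dimethyl-3-[(7Z,9E)-10-phenyldeca-7,9-dien-1-yl]tetrahydrofuro[3,2-c][1,2]dioxin-6(3H)-one | C[C@]1(CCCCCC/C=C\C=C\c2ccccc2)C[C@@]2(C)OC(=O)C[C@H]2OO1
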